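(The runs stem from a simulated flask for an exercise; the scatter is artificial.)

It was impossible to read either factor straight off the earlier runs. Their highest catalyst charge, 3.8 mM, lies below the 12 mM asked about, and no earlier run changed the partner charge.

all flasks: substrate 0.10 M

| run | partner | catalyst | added ligand | remark |
|---|---|---|---|---|
| south-west | 0.30 M | 2.5 mM | 4.2 mM | run made earlier |
| north-east | 0.30 M | 2.5 mM | 17 mM | run made earlier |
| east | 0.30 M | 3.8 mM | 8.5 mM | run made earlier |
| flask | 0.300 M | 2.5 mM | 8.5 mM |  |

- south-west (time / min: target / %): 6.00: 0; 15.0: 1.2; 30.0: 5.2; 50.0: 11.9
- north-east (time / min: target / %): 4.00: 0.5; 8.00: 0.5; 20.0: 1.9; 50.0: 9.3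
- east (time / min: target / %): 12.0: 1.4; 25.0: 5.1; 40.0: 10.6; 50.0: 15.3

(each reading ± 0.3 percentage points)

- factor on the rate of making target when 30% of the substrate are converted if partner is charged twice over
- factor on the rate when 30% of the substrate are converted if catalyst is charged at 12 mM instead

I read the last row of each table first, at 50.0 min. The south-west and north-east runs carry the flask's catalyst charge and gave 11.9% and 9.3% of target. Their added ligand has a geometric mean of 8.45 mM, close to the flask's 8.5 mM, so I took the geometric mean of the readings as well, 10.5%, as my estimate for the flask at that time. Then I went up the east table, which has the flask's ligand charge with 3.8 mM of catalyst: it shows 10.6% at 40.0 min, level with that estimate within a scatter of 0.3 percentage points.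

Each step towards target carries one catalyst, so I reasoned that free catalyst merely speeds the flask's clock, leaving the composition at a given conversion unchanged. I therefore used the clock order, the power of the catalyst charge by which that clock speeds up, 0.533: as read from these scattered readings, a clock running 1.25 times as fast on 1.52 times the charge. A catalyst staying single gives 1 on this scale, and one held wholly as dimer gives 0.5, since free catalyst then follows the square root of the charge. The reading lies near the lower mark, so I took the resting dimer as the main form. At fixed conversion and the flask's ligand charge the rate follows the clock, so my ratio was 2.31. Partner enters one of the two steps and not the other, so the clock order does not reach dbl, and I left that a guess.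

The forecast gave ratio 2.8 (2.3 to 3.5), above mine, and dbl 1.65 (1.33 to 1.9), holding that “the rate scales with free catalyst”.

The flask gave 2.31 for ratio and 1.20 for dbl.

    2 catalyst ⇌ resting dimer, settled at all times (K = 1.10 × 10⁵ /M)
    partner + catalyst + intermediate → catalyst + target (k = 14.0 /M²/s)
    substrate + catalyst → catalyst + intermediate (k = 0.980 /M/s)
    catalyst + added ligand ⇌ idle complex, settled at all times (K = 420 /M)

In the flask after 1.00 h the resting dimer, the catalyst's resting state, held 82.8% of the catalyst charged, against 13.3% as idle complex and 3.88% as catalyst itself. The clock order carries the flask's rate at 30% conversion, 0.0209 M/h at 1.04 h, to 0.0482 M/h at 12 mM of catalyst.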